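**Retrosynthetic overview**
1. The strategy rests on the 1,5-relationship between the ring ketone C11 and the side-chain ketone C15 through C12–C13–C14 (prostanoid numbering, cyclopentanone ring C8–C12). This is read as a 1,3-diketone enol (C11–C14–C15) that has taken up a C12=C13 vinyl group carried by C8.
2. Key disconnection: C11–C12 and C13–C14 are cut together (retro-De Mayo) to give the acyclic diketone 22. The cyclopentanone is the only ring of the target and is closed in this one photochemical step.
3. Diketone 22 comes from aldehyde 18 and heptan-2-one (aldol, then oxidation; C11–C14 bond). The vinyl group and the free C11 alcohol both arise from one lactol methylenation of δ-lactone 15; the lactone also tells C12 apart from the C1 ester.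
4. C9 is set by asymmetric hydrogenation of a β-keto ester, and C8 by anti-selective dianion alkylation with the (Z)-C1–C7 allylic bromide 6 made from hex-5-ynoic acid.
5. Endgame: desilylation and enzymatic ester hydrolysis under near-neutral conditions that spare the β-ketol.

Key step: step 15

Remark: atoms are numbered as in the prostanoic acid skeleton (C1 acid carbon, ring C8–C12, C9 carbinol, ketones at C11 and C15). The acyclic 1,3-diketone 22 is assumed to be largely enolised in hydrocarbon solvent, as simple β-diketones are. C1 is carried as a methyl ester so that the final deprotection needs neither strong acid nor base.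

**Route**

Step 1
Reactants: 1 hex-5-ynoic acid
Product: 3 7-hydroxyhept-5-ynoic acid, via lithium 6-lithiohex-5-ynoate 2 (not isolated)
Conditions: n-BuLi (2.1 equiv), THF, −78 → 0 °C; (CH2O)n, 0 °C → rt; 1 M HCl
Reagents that add atoms: paraformaldehyde (as formaldehyde), C=O
Why: Acetylide hydroxymethylation: the second equivalent of base deprotonates the terminal alkyne of the lithium carboxylate, and the acetylide adds to formaldehyde to install C7 with its oxygen.

Step 2
Reactants: 3 7-hydroxyhept-5-ynoic acid
Product: 4 methyl 7-hydroxyhept-5-ynoate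
Conditions: MeOH, H2SO4 (cat.), rt
Reagents that add atoms: methanol, CO
Why: Fischer esterification in excess methanol; the propargylic alcohol is inert to catalytic acid at room temperature.

Step 3
Reactants: 4 methyl 7-hydroxyhept-5-ynoate
Product: 5 methyl (5Z)-7-hydroxyhept-5-enoate
Conditions: H2 (1 atm), Pd/CaCO3–Pb(OAc)2 (Lindlar catalyst), quinoline, EtOAc, rt
Reagents that add atoms: none
Why: Lindlar semi-hydrogenation: syn delivery of hydrogen on the poisoned palladium surface should give the Z alkene C5=C6 and stop at the alkene stage.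

Step 4
Reactants: 5 methyl (5Z)-7-hydroxyhept-5-enoate
Product: 6 methyl (5Z)-7-bromohept-5-enoate
Conditions: CBr4, PPh3, CH2Cl2, 0 °C
Reagents that add atoms: carbon tetrabromide, BrC(Br)(Br)Br
Why: Appel bromination: SN2 displacement of the primary allylic oxyphosphonium by bromide at 0 °C should proceed without allylic transposition or loss of the Z geometry.

Step 5
Reactants: 7 methyl acetoacetate
Product: 9 methyl 5-(benzyloxy)-3-oxopentanoate, via dilithium dianion of methyl acetoacetate 8 (not isolated)
Conditions: LiN(i-Pr)2 (2.1 equiv), THF, 0 °C; BnOCH2Cl, −78 → 0 °C; 1 M HCl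
Reagents that add atoms: benzyl chloromethyl ether, ClCOCc1ccccc1
Why: γ-Alkylation of an acetoacetate dianion (Weiler alkylation): the more basic terminal carbanion reacts with the chloromethyl ether and adds C11 with a protected oxygen.

Step 6
Reactants: 9 methyl 5-(benzyloxy)-3-oxopentanoate
Product: 10 methyl (3S)-5-(benzyloxy)-3-hydroxypentanoate
Conditions: H2 (50 atm), RuCl2[(S)-BINAP] (0.5 mol%), MeOH, 50 °C
Reagents that add atoms: none
Why: Noyori asymmetric hydrogenation of a β-keto ester: the (S)-BINAP–ruthenium catalyst reduces the chelated ketone from one face to set C9 as S, and the homogeneous catalyst does not hydrogenolyse the benzyl ether.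

Step 7
Reactants: 10 methyl (3S)-5-(benzyloxy)-3-hydroxypentanoate; 6 methyl (5Z)-7-bromohept-5-enoate
Product: 12 methyl (2S,3S)-5-(benzyloxy)-3-hydroxy-2-[(2Z)-7-methoxy-7-oxohept-2-en-1-yl]pentanoate, via dilithium alkoxide enolate 11 (not isolated)
Conditions: LiN(i-Pr)2 (2.2 equiv), THF, −78 → −20 °C; 6, DMPU, −78 → −10 °C; 1 M HCl
Reagents that add atoms: none
Why: Fráter–Seebach alkylation: the allylic bromide attacks the six-membered lithium chelate of the alkoxide enolate on the face opposite the C10 chain, which sets C8 anti to the C9 oxygen (2S,3S), and alkylation at low temperature should outrun attack on the distal methyl ester.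

Step 8
Reactants: 12 methyl (2S,3S)-5-(benzyloxy)-3-hydroxy-2-[(2Z)-7-methoxy-7-oxohept-2-en-1-yl]pentanoate
Product: 14 methyl (5Z)-7-[(3S,4S)-4-hydroxy-2-oxooxan-3-yl]hept-5-enoate, via debenzylated diol ester 13 (not isolated)
Conditions: BCl3 (3 equiv), C6HMe5 (3 equiv), CH2Cl2, −78 → −40 °C; H2O; then TsOH·H2O (5 mol%), CH2Cl2, rt
Reagents that add atoms: none
Why: Lewis-acid cleavage of the benzyl ether with pentamethylbenzene as cation scavenger (no hydrogenation, so the Z alkene survives) frees the C11 hydroxyl, and acid-catalysed lactonisation of the δ-hydroxy ester onto C12 then gives the cis-3,4-disubstituted δ-lactone and distinguishes C12 from the C1 ester.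

Step 9
Reactants: 14 methyl (5Z)-7-[(3S,4S)-4-hydroxy-2-oxooxan-3-yl]hept-5-enoate
Product: 15 methyl (5Z)-7-[(3S,4S)-4-[(tert-butyldimethylsilyl)oxy]-2-oxooxan-3-yl]hept-5-enoate
Conditions: TBSOTf, 2,6-lutidine, CH2Cl2, −78 → 0 °C
Reagents that add atoms: tert-butyldimethylsilyl trifluoromethanesulfonate, CC(C)(C)[Si](C)(C)OS(=O)(=O)C(F)(F)F
Why: Silylation of the hindered secondary alcohol with the silyl triflate and a non-nucleophilic base protects C9 without enolising the lactone.

Step 10
Reactants: 15 methyl (5Z)-7-[(3S,4S)-4-[(tert-butyldimethylsilyl)oxy]-2-oxooxan-3-yl]hept-5-enoate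
Product: 16 methyl (5Z)-7-[(3S,4S)-4-[(tert-butyldimethylsilyl)oxy]-2-hydroxyoxan-3-yl]hept-5-enoate (anomer mixture)
Conditions: i-Bu2AlH (1.1 equiv), CH2Cl2, −78 °C; aq. Rochelle salt
Reagents that add atoms: none
Why: Partial reduction of a lactone to a lactol: the δ-lactone carbonyl is more electrophilic than the acyclic methyl ester and its tetrahedral aluminate is stable at −78 °C, so one equivalent of hydride should stop at the lactol and leave C1 untouched.

Step 11
Reactants: 16 methyl (5Z)-7-[(3S,4S)-4-[(tert-butyldimethylsilyl)oxy]-2-hydroxyoxan-3-yl]hept-5-enoate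
Product: 17 methyl (5Z,8R,9S)-9-[(tert-butyldimethylsilyl)oxy]-8-ethenyl-11-hydroxyundec-5-enoate
Conditions: Ph3PCH3Br (3.5 equiv), n-BuLi (3.3 equiv), THF, 0 °C; then 16, 0 °C → rt
Reagents that add atoms: methyltriphenylphosphonium bromide, C[P+](c1ccccc1)(c1ccccc1)c1ccccc1.[Br-]
Why: Wittig methylenation of the ring-opened hydroxy aldehyde form of the lactol turns C12 into the vinyl group (C12=C13) and releases the C11 primary alcohol in the same operation; the lithium counter-ion is chosen to slow oxygen-to-oxygen silyl transfer to the new alkoxide.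

Step 12
Reactants: 17 methyl (5Z,8R,9S)-9-[(tert-butyldimethylsilyl)oxy]-8-ethenyl-11-hydroxyundec-5-enoate
Product: 18 methyl (5Z,8R,9S)-9-[(tert-butyldimethylsilyl)oxy]-8-ethenyl-11-oxoundec-5-enoate
Conditions: Dess–Martin periodinane (1.3 equiv), CH2Cl2, 0 °C → rt
Reagents that add atoms: none
Why: Dess–Martin oxidation of the primary alcohol to the aldehyde under near-neutral conditions that leave the silyl ether, both alkenes and the ester alone.

Step 13
Reactants: 18 methyl (5Z,8R,9S)-9-[(tert-butyldimethylsilyl)oxy]-8-ethenyl-11-oxoundec-5-enoate; 19 heptan-2-one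
Product: 21 methyl (5Z,8R,9S)-9-[(tert-butyldimethylsilyl)oxy]-8-ethenyl-11-hydroxy-13-oxooctadec-5-enoate (C11 epimers), via lithium hept-1-en-2-olate 20 (not isolated)
Conditions: 19 (1.3 equiv), LiN(i-Pr)2 (1.25 equiv), THF, −78 °C; then 18, −78 °C; AcOH quench
Reagents that add atoms: none
Why: Directed aldol addition: kinetic deprotonation of heptan-2-one at its methyl group and addition of the lithium enolate to the aldehyde at −78 °C forms the C11–C14 bond, and the configuration at C11 is irrelevant because this carbinol is oxidised next.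

Step 14
Reactants: 21 methyl (5Z,8R,9S)-9-[(tert-butyldimethylsilyl)oxy]-8-ethenyl-11-hydroxy-13-oxooctadec-5-enoate
Product: 22 methyl (5Z,8R,9S)-9-[(tert-butyldimethylsilyl)oxy]-8-ethenyl-11,13-dioxooctadec-5-enoate
Conditions: Dess–Martin periodinane (1.3 equiv), CH2Cl2, 0 °C → rt
Reagents that add atoms: none
Why: Dess–Martin oxidation of the β-hydroxy ketone gives the 1,3-diketone, which should exist mainly as its hydrogen-bonded enol and needs only a small excess of oxidant to avoid attack at the doubly activated C14.

Step 15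
Reactants: 22 methyl (5Z,8R,9S)-9-[(tert-butyldimethylsilyl)oxy]-8-ethenyl-11,13-dioxooctadec-5-enoate
Product: 24 methyl (5Z)-7-[(1R,2R,5S)-5-[(tert-butyldimethylsilyl)oxy]-3-oxo-2-(3-oxooctyl)cyclopentyl]hept-5-enoate, via cyclobutanol photoadduct 23 (not isolated)
Conditions: hν (300 nm, Pyrex), degassed cyclohexane (5 mM), 20 °C
Reagents that add atoms: none
Why: De Mayo reaction: excitation of the hydrogen-bonded enol of 22 (enol double bond C11=C14 conjugated with the C15 carbonyl) leads to bonding of C11 to the inner vinyl carbon C12, and the resulting 1,4-biradical at C13 and C14 collapses to the cis-fused bicyclo[3.2.0]heptan-1-ol 23, whose strained β-hydroxy ketone opens by retro-aldol cleavage of C11–C14 to the 1,5-diketone 24. The closest known reaction type is the intramolecular enol–alkene (2+2) photocycloaddition of alkenyl 1,3-diketones followed by spontaneous retro-aldol fragmentation. The cyclopentanone ring (C8–C12) closes in the first bond-forming event by 1,5-closure (five-membered, exo to the vinyl group, the rule of five), and the cyclobutane that follows is only transient. The new stereocentre C12 is controlled by C8 and C9: their substituents should take the convex face of the bicycle so that C13 ends trans to the C7 chain, and because C12 lies next to the C11 ketone any cis epimer can be equilibrated to the favoured trans arrangement. The step needs selectivity for the vinyl group over the C5–C6 alkene, for the straight over the crossed adduct and for the C11 enol over the C15 enol; the three-atom tether C10–C9–C8 secures all three, since every alternative needs a ring larger than five in the first bond formation. Irradiation near 300 nm, where the enol absorbs far more strongly than the product ketones, and stopping at full conversion should limit secondary photochemistry.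

Step 16
Reactants: 24 methyl (5Z)-7-[(1R,2R,5S)-5-[(tert-butyldimethylsilyl)oxy]-3-oxo-2-(3-oxooctyl)cyclopentyl]hept-5-enoate
Product: 25 methyl (5Z)-7-[(1R,2R,5S)-5-hydroxy-3-oxo-2-(3-oxooctyl)cyclopentyl]hept-5-enoate
Conditions: HF·pyridine, pyridine, THF, 0 °C
Reagents that add atoms: none
Why: Fluoride-mediated desilylation with pyridine-buffered HF·pyridine, a mild method for silyl ethers of β-hydroxy cyclopentanones under which the ketol should not eliminate to the enone.

Step 17
Reactants: 25 methyl (5Z)-7-[(1R,2R,5S)-5-hydroxy-3-oxo-2-(3-oxooctyl)cyclopentyl]hept-5-enoate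
Product: 26 13,14-dihydro-15-keto-prostaglandin D2, (5Z)-7-[(1R,2R,5S)-5-hydroxy-3-oxo-2-(3-oxooctyl)cyclopentyl]hept-5-enoic acid
Conditions: porcine liver esterase, 0.1 M phosphate buffer (pH 7.0)/acetone, 30 °C
Reagents that add atoms: water, O
Why: Enzymatic ester hydrolysis at pH 7 frees the acid without the acid or base that would dehydrate the β-ketol or epimerise C12.

**Compound list**
1 | hex-5-ynoic acid | C#CCCCC(=O)O | starting material
2 | lithium 6-lithiohex-5-ynoate (not isolated) | [Li]C#CCCCC(=O)[O-].[Li+] | intermediate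
3 | 7-hydroxyhept-5-ynoic acid | OCC#CCCCC(=O)O | intermediate
4 | methyl 7-hydroxyhept-5-ynoate | OCC#CCCCC(=O)OC | intermediate
5 | methyl (5Z)-7-hydroxyhept-5-enoate | OC/C=C\CCCC(=O)OC | intermediate
6 | methyl (5Z)-7-bromohept-5-enoate | BrC/C=C\CCCC(=O)OC | intermediate
7 | methyl acetoacetate | CC(=O)CC(=O)OC | starting material
8 | dilithium dianion of methyl acetoacetate (not isolated) | [Li+].[Li+].[CH2-]C(=O)[CH-]C(=O)OC | intermediate
9 | methyl 5-(benzyloxy)-3-oxopentanoate | O=C(CCOCc1ccccc1)CC(=O)OC | intermediate
10 | methyl (3S)-5-(benzyloxy)-3-hydroxypentanoate | c1ccccc1COCC[C@H](O)CC(=O)OC | intermediate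
11 | dilithium alkoxide enolate of 10 (not isolated) | COC([O-])=C[C@@H]([O-])CCOCc1ccccc1.[Li+].[Li+] | intermediate
12 | methyl (2S,3S)-5-(benzyloxy)-3-hydroxy-2-[(2Z)-7-methoxy-7-oxohept-2-en-1-yl]pentanoate (C8/C9 anti) | c1ccccc1COCC[C@H](O)[C@@H](C(=O)OC)C/C=C\CCCC(=O)OC | intermediate
13 | methyl (2S,3S)-3,5-dihydroxy-2-[(2Z)-7-methoxy-7-oxohept-2-en-1-yl]pentanoate (not isolated) | OCC[C@H](O)[C@@H](C(=O)OC)C/C=C\CCCC(=O)OC | intermediate
14 | methyl (5Z)-7-[(3S,4S)-4-hydroxy-2-oxooxan-3-yl]hept-5-enoate (cis lactone) | O=C1OCC[C@H](O)[C@@H]1C/C=C\CCCC(=O)OC | intermediate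
15 | methyl (5Z)-7-[(3S,4S)-4-[(tert-butyldimethylsilyl)oxy]-2-oxooxan-3-yl]hept-5-enoate | O=C1OCC[C@H](O[Si](C)(C)C(C)(C)C)[C@@H]1C/C=C\CCCC(=O)OC | intermediate
16 | methyl (5Z)-7-[(3S,4S)-4-[(tert-butyldimethylsilyl)oxy]-2-hydroxyoxan-3-yl]hept-5-enoate (anomer mixture) | OC1OCC[C@H](O[Si](C)(C)C(C)(C)C)[C@@H]1C/C=C\CCCC(=O)OC | intermediate
17 | methyl (5Z,8R,9S)-9-[(tert-butyldimethylsilyl)oxy]-8-ethenyl-11-hydroxyundec-5-enoate | OCC[C@H](O[Si](C)(C)C(C)(C)C)[C@@H](C=C)C/C=C\CCCC(=O)OC | intermediate
18 | methyl (5Z,8R,9S)-9-[(tert-butyldimethylsilyl)oxy]-8-ethenyl-11-oxoundec-5-enoate | O=CC[C@H](O[Si](C)(C)C(C)(C)C)[C@@H](C=C)C/C=C\CCCC(=O)OC | intermediate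
19 | heptan-2-one | CCCCCC(C)=O | starting material
20 | lithium hept-1-en-2-olate (not isolated) | [Li+].[O-]C(=C)CCCCC | intermediate
21 | methyl (5Z,8R,9S)-9-[(tert-butyldimethylsilyl)oxy]-8-ethenyl-11-hydroxy-13-oxooctadec-5-enoate (C11 epimers) | CCCCCC(=O)CC(O)C[C@H](O[Si](C)(C)C(C)(C)C)[C@@H](C=C)C/C=C\CCCC(=O)OC | intermediate
22 | methyl (5Z,8R,9S)-9-[(tert-butyldimethylsilyl)oxy]-8-ethenyl-11,13-dioxooctadec-5-enoate (photoprecursor, C8/C9 anti, mainly enol) | CCCCCC(=O)CC(=O)C[C@H](O[Si](C)(C)C(C)(C)C)[C@@H](C=C)C/C=C\CCCC(=O)OC | intermediate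
23 | cyclobutanol photoadduct (not isolated): cis-fused bicyclo[3.2.0]heptan-1-ol with the hydroxyl on ring-fusion carbon C11, hexanoyl on C14 (both epimers), and the C7 chain and silyloxy group on the convex face | CCCCCC(=O)C1C[C@@H]2[C@@H](C/C=C\CCCC(=O)OC)[C@@H](O[Si](C)(C)C(C)(C)C)C[C@]12O | intermediate
24 | methyl (5Z)-7-[(1R,2R,5S)-5-[(tert-butyldimethylsilyl)oxy]-3-oxo-2-(3-oxooctyl)cyclopentyl]hept-5-enoate | CCCCCC(=O)CC[C@H]1C(=O)C[C@H](O[Si](C)(C)C(C)(C)C)[C@@H]1C/C=C\CCCC(=O)OC | intermediate
25 | methyl (5Z)-7-[(1R,2R,5S)-5-hydroxy-3-oxo-2-(3-oxooctyl)cyclopentyl]hept-5-enoate | CCCCCC(=O)CC[C@H]1C(=O)C[C@H](O)[C@@H]1C/C=C\CCCC(=O)OC | intermediate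
26 | 13,14-dihydro-15-keto-prostaglandin D2, (5Z)-7-[(1R,2R,5S)-5-hydroxy-3-oxo-2-(3-oxooctyl)cyclopentyl]hept-5-enoic acid | CCCCCC(=O)CC[C@H]1C(=O)C[C@H](O)[C@@H]1C/C=C\CCCC(=O)O | target

**Step count**
Total: 17 steps. Longest linear sequence: 15 steps (steps 1–4, then 7–17).

**Steps most likely to fail, with fallbacks**

Step 15 (photocycloaddition and fragmentation).
- What may go wrong: triplet energy transfer from the product ketones could isomerise the C5–C6 alkene; the product could be lost to secondary photocleavage on over-irradiation; cycloaddition could go partly through the crossed mode or the other enol. Incomplete control of C12 is not counted here, because equilibration next to the C11 ketone (neutral alumina or KOAc in MeOH) should correct it.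
- Fallback: it sets out from 22 and returns at 24. Treating 22 with BF3·OEt2 in CH2Cl2 at room temperature should give the difluoroboron chelate of the diketone F1. This chelate has a single, fixed chromophore that absorbs at longer wavelength and is known to add to alkenes from its singlet excited state. Irradiation near 350 nm in MeCN should give the boron-bound cyclobutane adduct F2. Work-up with aqueous NaOAc in MeOH should remove boron and trigger the retro-aldol opening to 24.

Step 10 (partial reduction of the lactone).
- What may go wrong: competing reduction of the C1 methyl ester, or over-reduction of the lactol to the diol.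
- Fallback: it sets out from 15 and returns at 17. Hydrolysis of the methyl ester with Me3SnOH (1,2-dichloroethane, 70 °C; acidic work-up recloses any opened lactone) should give the lactone acid F3. With i-Bu2AlH (2.2 equiv, CH2Cl2, −78 °C) the aluminium carboxylate formed from the first equivalent resists hydride, so the reduction should stop at the lactol acid F4. Methylenation with excess Ph3P=CH2 as in step 11 should give the vinyl hydroxy acid F5. Me3SiCHN2 in MeOH/toluene should then re-form the methyl ester 17.

Step 11 (lactol methylenation).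
- What may go wrong: base-induced epimerisation at C8 or β-elimination of the silyloxy group in the open hydroxy aldehyde; transfer of the silyl group from the C9 oxygen to the new C11 alkoxide; sluggish opening of the lactol.
- Fallback: it sets out from 16 and returns at 17. Addition of the weakly basic organocerium reagent from Me3SiCH2MgCl and CeCl3 (THF, −78 → 0 °C) should give the β-hydroxysilane diol F6. Acid-promoted Peterson elimination (cat. BF3·OEt2, CH2Cl2, 0 °C) should then give 17 without passing through a potassium or lithium alkoxide.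

**Further compounds**
F1 | step 15 | difluoroboron chelate of diketone 22 | CCCCCC1=[O+][B-](F)(F)OC(=C1)C[C@H](O[Si](C)(C)C(C)(C)C)[C@@H](C=C)C/C=C\CCCC(=O)OC
F2 | step 15 | boron-bound cyclobutane photoadduct (difluoroboron chelate of 23) | CCCCCC(=[O+]3)C1C[C@@H]2[C@@H](C/C=C\CCCC(=O)OC)[C@@H](O[Si](C)(C)C(C)(C)C)C[C@]12O[B-]3(F)F
F3 | step 10 | (5Z)-7-[(3S,4S)-4-[(tert-butyldimethylsilyl)oxy]-2-oxooxan-3-yl]hept-5-enoic acid | O=C1OCC[C@H](O[Si](C)(C)C(C)(C)C)[C@@H]1C/C=C\CCCC(=O)O
F4 | step 10 | (5Z)-7-[(3S,4S)-4-[(tert-butyldimethylsilyl)oxy]-2-hydroxyoxan-3-yl]hept-5-enoic acid | OC1OCC[C@H](O[Si](C)(C)C(C)(C)C)[C@@H]1C/C=C\CCCC(=O)O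
F5 | step 10 | (5Z,8R,9S)-9-[(tert-butyldimethylsilyl)oxy]-8-ethenyl-11-hydroxyundec-5-enoic acid | OCC[C@H](O[Si](C)(C)C(C)(C)C)[C@@H](C=C)C/C=C\CCCC(=O)O
F6 | step 11 | methyl (5Z,8R,9S)-9-[(tert-butyldimethylsilyl)oxy]-11-hydroxy-8-[1-hydroxy-2-(trimethylsilyl)ethyl]undec-5-enoate (carbinol epimers) | OCC[C@H](O[Si](C)(C)C(C)(C)C)[C@@H](C(O)C[Si](C)(C)C)C/C=C\CCCC(=O)OC
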